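**Assumptions (one line each):** (+)-sclareolide, 5-hydroxy-2-methoxybenzaldehyde and (R)-(−)-mevalonolactone are taken as commercial. The facial sense of the catalytic epoxidation (Step 11) is not known for this substrate, and the route is written for the catalyst that gives the (1R,6S) epoxide; the two epoxide diastereomers are separable because the drimane is homochiral.

## Retrosynthetic overview

1. Target ⇐ one acid step (dimethyl ketal → enedione, SEM ester → CO2H) from 17 ⇐ esterification of epoxy-monoketal alcohol 13 with HMG half-ester 16, whose stereocentre comes from (R)-mevalonolactone.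
2. 13 ⇐ nucleophilic epoxidation of quinone monoketal 12 ⇐ PhI(OAc)2/MeOH dearomatisation of p-methoxyphenol 11. Placing the free OH ortho to the terpenyl arm fixes which C=C is epoxidised.
3. 11 ⇐ sp3–sp2 Negishi coupling of the albicanyl zinc reagent (from iodide 5) with aryl bromide 9.
4. 5 ⇐ (+)-sclareolide by DIBAL reduction, Suárez β-fragmentation (excises C12) and exo-selective dehydration. 9 ⇐ 5-hydroxy-2-methoxybenzaldehyde.
5. Ring order: decalin (chiral pool, never broken) → arene (purchased) → dearomatised cyclohexadienone → oxirane last.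

Abbreviation: "AlbCH2–" = [(1S,4aS,8aS)-5,5,8a-trimethyl-2-methylidenedecahydronaphthalen-1-yl]methyl (drim-8(12)-en-11-yl; 5α-H, 9α-H, 10β-Me).

## Route

**Step 1**
Reactants: 1, (+)-sclareolide
Product: 2, sclareolide lactol ((3aR,5aS,9aS,9bR)-3a,6,6,9a-tetramethyldodecahydronaphtho[2,1-b]furan-2-ol, anomer mixture)
Conditions: DIBAL-H (1.1 equiv), CH2Cl2, −78 °C
Reagents that add atoms: none
Why: Partial lactone reduction to the lactol at low temperature; the ring stereocentres are untouched and the anomeric mixture is inconsequential.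

**Step 2**
Reactants: 2, lactol
Product: 3, (1R,2R,4aS,8aS)-1-(iodomethyl)-2,5,5,8a-tetramethyldecahydronaphthalen-2-yl formate (11-iododriman-8α-yl formate)
Conditions: PhI(OAc)2, I2, CH2Cl2, hν (visible), rt
Reagents that add atoms: iodine, II
Why: Suárez hypoiodite reaction; the anomeric alkoxy radical β-fragments the C11–C12 bond, C12 stays as the formate on O-8 and the primary C11 radical is trapped by iodine, with C5/C8/C9/C10 unaffected.

**Step 3**
Reactants: 3, iodo formate
Product: 4, (1R,2R,4aS,8aS)-1-(iodomethyl)-2,5,5,8a-tetramethyldecahydronaphthalen-2-ol (11-iododriman-8α-ol)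
Conditions: K2CO3 (cat.), MeOH, 0 °C, 30 min
Reagents that add atoms: none
Why: Formate transesterification is fast at 0 °C, whereas the hindered primary iodide and the barely ionised tertiary alcohol do not close to the oxetane.

**Step 4**
Reactants: 4, iodo alcohol
Product: 5, albicanyl iodide ((1S,4aS,8aS)-1-(iodomethyl)-5,5,8a-trimethyl-2-methylidenedecahydronaphthalene)
Conditions: SOCl2, Et3N, CH2Cl2, −78 °C; AgNO3–SiO2 chromatography
Reagents that add atoms: none
Why: E2 dehydration via the chlorosulfite; the equatorial 8α leaving group has an anti-periplanar hydrogen only on the axial 8β-methyl, so the exocyclic 8(12)-alkene dominates and minor endocyclic isomers are removed on silver-nitrate silica.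

**Step 5**
Reactants: 6, 5-hydroxy-2-methoxybenzaldehyde
Product: 7, 3-(hydroxymethyl)-4-methoxyphenol
Conditions: NaBH4, MeOH, 0 °C
Reagents that add atoms: none
Why: Simple borohydride reduction of the aldehyde.

**Step 6**
Reactants: 7
Product: 8, 2-bromo-5-(hydroxymethyl)-4-methoxyphenol
Conditions: NBS (1.0 equiv), MeCN, −10 → 0 °C
Reagents that add atoms: N-bromosuccinimide, O=C1CCC(=O)N1Br
Why: Electrophilic aromatic bromination ortho to the phenol OH at the less hindered ortho position (para to the CH2OH-bearing carbon); brominating the alcohol rather than the aldehyde avoids attack between OH and CHO.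

**Step 7**
Reactants: 8
Product: 9, tert-butyl[(4-bromo-5-{[tert-butyl(dimethyl)silyl]oxy}-2-methoxyphenyl)methoxy]dimethylsilane
Conditions: TBSCl (2.5 equiv), imidazole, DMF, rt
Reagents that add atoms: TBSCl, CC(C)(C)[Si](C)(C)Cl
Why: Silylation of both acidic OH groups so the aryl bromide tolerates the organozinc.

**Step 8**
Reactants: 5, albicanyl iodide; 9, aryl bromide
Product: 10, tert-butyl{[4-(AlbCH2)-5-{[tert-butyl(dimethyl)silyl]oxy}-2-methoxyphenyl]methoxy}dimethylsilane
Conditions: 5, Zn dust (TMSCl/BrCH2CH2Br-activated), LiCl, THF, 40 °C; then 9, Pd(OAc)2 (3 mol %), SPhos (6 mol %), THF, 50 °C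
Reagents that add atoms: none
Why: Negishi sp3–sp2 cross-coupling; zinc inserts into the primary C–I bond and Pd/SPhos gives reductive elimination faster than β-hydride elimination, and C9 is not a reacting centre so its configuration is retained.

**Step 9**
Reactants: 10
Product: 11, 2-(AlbCH2)-5-(hydroxymethyl)-4-methoxyphenol
Conditions: TBAF (2.5 equiv), THF, 0 °C → rt (degassed)
Reagents that add atoms: none
Why: Fluoride cleaves both the aryl and the primary silyl ether; the exocyclic alkene is inert.

**Step 10**
Reactants: 11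
Product: 12, 2-(AlbCH2)-5-(hydroxymethyl)-4,4-dimethoxycyclohexa-2,5-dien-1-one
Conditions: PhI(OAc)2 (1.1 equiv), NaHCO3, MeOH, 0 °C
Reagents that add atoms: methanol, CO
Why: Hypervalent-iodine oxidative dearomatisation of a p-methoxyphenol; the carbonyl forms at the former phenol carbon (next to the terpenyl-bearing carbon) and the ketal at the former OMe carbon, giving a single monoketal regioisomer.

**Step 11**
Reactants: 12
Product: 13, (1R,6S)-1-(AlbCH2)-4-(hydroxymethyl)-5,5-dimethoxy-7-oxabicyclo[4.1.0]hept-3-en-2-one
Conditions: t-BuOOH, aq. NaOH, N-benzylcinchoninium or N-benzylcinchonidinium chloride (10 mol %, the pseudoenantiomer chosen for the required face), toluene, 0 °C → rt; chromatographic removal of the minor epoxide diastereomer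
Reagents that add atoms: tert-butyl hydroperoxide, CC(C)(C)OO
Why: Weitz–Scheffer nucleophilic epoxidation under chiral phase-transfer catalysis; peroxide adds only at the unsubstituted β-carbon, so the terpenyl-bearing C=C is epoxidised and the β-substituted CH2OH alkene is not. The ring enforces the cis epoxide, and the chiral ammonium ion pair selects the face giving (1R,6S).

**Step 12**
Reactants: 14, (R)-(−)-mevalonolactone
Product: 15, [2-(trimethylsilyl)ethoxy]methyl (3R)-3,5-dihydroxy-3-methylpentanoate
Conditions: KOH (1.0 equiv), H2O, rt, evaporate; SEMCl (1.05 equiv), DMF, 0 °C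
Reagents that add atoms: potassium hydroxide, [K+].[OH-]; SEMCl, C[Si](C)(C)CCOCCl
Why: Lactone saponification then carboxylate O-alkylation; the tertiary carbinol stereocentre is not touched.

**Step 13**
Reactants: 15
Product: 16, (3R)-3-hydroxy-3-methyl-5-oxo-5-{[2-(trimethylsilyl)ethoxy]methoxy}pentanoic acid
Conditions: TEMPO (cat.), NaOCl (cat.), NaClO2, MeCN / pH 6.7 phosphate buffer, 35 °C
Reagents that add atoms: sodium chlorite, [Na+].[O-]Cl=O
Why: TEMPO/chlorite (Zhao) oxidation takes the primary alcohol to the acid at near-neutral pH; the tertiary alcohol and the SEM ester are inert, giving an enantiopure, end-differentiated HMG unit.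

**Step 14**
Reactants: 13, epoxy-monoketal alcohol; 16, HMG half-ester acid
Product: 17, [(1S,6R)-6-(AlbCH2)-2,2-dimethoxy-5-oxo-7-oxabicyclo[4.1.0]hept-3-en-3-yl]methyl SEM (3R)-3-hydroxy-3-methylpentanedioate
Conditions: EDC·HCl, DMAP (cat.), CH2Cl2, 0 °C → rt
Reagents that add atoms: none
Why: Steglich-type esterification of the primary allylic alcohol; the tertiary β-hydroxyl does not compete and no stereocentre is involved.

**Step 15**
Reactants: 17
Product: 18, 4'-oxomacrophorin D
Conditions: 48 % aq. HF, MeCN, 0 °C → rt
Reagents that add atoms: water, O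
Why: Aqueous-acid hydrolysis of the dimethyl ketal unveils the epoxy-enedione and the same medium cleaves the SEM acylal ester to the free acid. HF/MeCN is mild enough to leave the epoxide, exocyclic alkene, allylic ester and tertiary alcohol intact. Freeing the SEM arm inverts the CIP ranking of the two HMG arms, so the (3R) centre of 17 becomes the required (S) centre without any bond change at carbon.

## Compound list

1 | (+)-sclareolide | C[C@@]12CC[C@H]3C(C)(C)CCC[C@]3(C)[C@H]1CC(=O)O2 | starting material
2 | sclareolide lactol | C[C@@]12CC[C@H]3C(C)(C)CCC[C@]3(C)[C@H]1CC(O)O2 | intermediate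
3 | 11-iododriman-8α-yl formate | C[C@@]1(OC=O)CC[C@H]2C(C)(C)CCC[C@]2(C)[C@H]1CI | intermediate
4 | 11-iododriman-8α-ol | C[C@@]1(O)CC[C@H]2C(C)(C)CCC[C@]2(C)[C@H]1CI | intermediate
5 | albicanyl iodide (11-iododrim-8(12)-ene) | C=C1CC[C@H]2C(C)(C)CCC[C@]2(C)[C@H]1CI | intermediate
6 | 5-hydroxy-2-methoxybenzaldehyde | COc1ccc(O)cc1C=O | starting material
7 | 3-(hydroxymethyl)-4-methoxyphenol | COc1ccc(O)cc1CO | intermediate
8 | 2-bromo-5-(hydroxymethyl)-4-methoxyphenol | COc1cc(Br)c(O)cc1CO | intermediate
9 | bis-TBS ether of 8 | COc1cc(Br)c(O[Si](C)(C)C(C)(C)C)cc1CO[Si](C)(C)C(C)(C)C | intermediate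
10 | Negishi product (bis-TBS albicanyl arene) | C=C1CC[C@H]2C(C)(C)CCC[C@]2(C)[C@H]1Cc1cc(OC)c(CO[Si](C)(C)C(C)(C)C)cc1O[Si](C)(C)C(C)(C)C | intermediate
11 | 2-(AlbCH2)-5-(hydroxymethyl)-4-methoxyphenol | C=C1CC[C@H]2C(C)(C)CCC[C@]2(C)[C@H]1Cc1cc(OC)c(CO)cc1O | intermediate
12 | quinone monoketal | C=C1CC[C@H]2C(C)(C)CCC[C@]2(C)[C@H]1CC1=CC(OC)(OC)C(CO)=CC1=O | intermediate
13 | (1R,6S)-epoxy monoketal alcohol | C=C1CC[C@H]2C(C)(C)CCC[C@]2(C)[C@H]1C[C@@]12O[C@@H]1C(OC)(OC)C(CO)=CC2=O | intermediate
14 | (R)-(−)-mevalonolactone | C[C@@]1(O)CCOC(=O)C1 | starting material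
15 | SEM (R)-mevalonate | C[C@@](CC(=O)OCOCC[Si](C)(C)C)(O)CCO | intermediate
16 | (3R)-HMG mono-SEM ester | C[C@@](CC(=O)OCOCC[Si](C)(C)C)(O)CC(=O)O | intermediate
17 | SEM-protected ketal of target | C=C1CC[C@H]2C(C)(C)CCC[C@]2(C)[C@H]1C[C@@]12O[C@@H]1C(OC)(OC)C(COC(=O)C[C@@](C)(O)CC(=O)OCOCC[Si](C)(C)C)=CC2=O | intermediate
18 | 4'-oxomacrophorin D | C=C1CC[C@H]2C(C)(C)CCC[C@]2(C)[C@H]1C[C@@]12O[C@@H]1C(=O)C(COC(=O)C[C@@](C)(O)CC(=O)O)=CC2=O | target

## Summary

Total steps: 15.
Longest linear sequence: 10 (sclareolide: Steps 1–4, 8–11, 14, 15). The aryl branch is 9 and the HMG branch is 4.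

Three steps most likely to fail, each with a fallback that changes the approach:

1. **Step 11 (face selectivity of the epoxidation).** The catalyst's level of induction on this α-alkyl monoketal is not established. Fallback: switch from catalyst control to auxiliary control by replacing the dimethyl ketal with a C2-symmetric chiral diol spiroketal (hydrobenzoin or pentane-2,4-diol type) and epoxidising with achiral t-BuOOH/DBU.
2. **Step 8 (Negishi coupling of a β-branched, homoallylic primary zinc reagent with a hindered, electron-rich aryl bromide).** Fallback: reverse the polarity. Lithiate 9 (t-BuLi), add it to albicanal (from 5 via the alcohol and Dess–Martin oxidation), and remove the benzylic hydroxyl by Barton–McCombie deoxygenation.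
3. **Step 4 (exo versus endo dehydration, and separation of iodide isomers).** Fallback: degrade sclareolide by MeLi addition and Baeyer–Villiger oxidation to 11-acetoxydriman-8α-ol, dehydrate at the acetate stage where albicanyl and drimenyl acetates separate well, then hydrolyse and convert to 5 by Appel iodination.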